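Assumption: the SMILES fixes C1 and C3 (both S) but not the sense of the hindered biaryl axis, so the route fixes (1S,3S) and delivers the axis as two separable atropo-diastereomers, each of which matches the structure as drawn.

**Retrosynthetic overview**
1. Target 13 ⇐ 12 by O-methylation of the single free naphthol OH.
2. 12 ⇐ 11 + 6: the C5–C1' biaryl bond, made last by phenol-oxidative cross-coupling para to the naphthol OH.
3. 6 ⇐ 5 ⇐ 3: the nitrogen ring is closed by enzymatic amination of aryl δ-diketone 3 and spontaneous ketimine formation (sets C3), then trans-selective imine reduction (sets C1); 3 ⇐ 1 by ring acetylation.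
4. 11 ⇐ 10: the second carbocycle of the naphthalene is closed by intramolecular aldol condensation of δ-diketone 10; 10 ⇐ 7 + 8 by aryne insertion.
5. Ring order: the nitrogen ring (steps 2–3) and the naphthalene ring (step 4) are built in parallel, each from an aryl 1,5-diketone, and the two halves are then joined.

**Route**

Step 1
Reactants: 1 1-(3,5-dimethoxyphenyl)propan-2-one
Product: 3 1-(2-acetyl-3,5-dimethoxyphenyl)propan-2-one, via benzopyrylium salt 2 (not isolated)
Conditions: Ac2O, HBF4·OEt2 (1.1 equiv), 0 °C to rt; then poured into aq. NaOAc/Et2O, rt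
Reagents that add atoms: acetic anhydride CC(=O)OC(C)=O; water O
Why: Friedel–Crafts acylation at the ring carbon ortho to the side chain and para to a methoxy group (the site where orcinol dimethyl ether is acylated) is trapped by the enol oxygen as the 2-benzopyrylium ion, which aqueous acetate opens to the δ-diketone; no stereocentre is formed.

Step 2
Reactants: 3 1-(2-acetyl-3,5-dimethoxyphenyl)propan-2-one
Product: 5 (3S)-6,8-dimethoxy-1,3-dimethyl-3,4-dihydroisoquinoline, via amino ketone 4 (not isolated)
Conditions: (S)-selective ω-transaminase (Silicibacter pomeroyi enzyme), pyridoxal 5'-phosphate (1 mM), iPrNH2 (0.5 M), phosphate buffer pH 7.5, 10% DMSO, 30 °C, 24 h; then pH 11, EtOAc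
Reagents that add atoms: isopropylamine CC(C)N
Why: Biocatalytic transamination aminates only the unhindered benzyl methyl ketone (the aryl ketone between two ortho substituents is no substrate), the (S)-selective enzyme holds the methyl group in its small pocket so C3 is formed as S, and the amine then condenses with the aryl ketone to the six-membered ketimine, which pulls the equilibrium (the known monoamination–cyclisation of 1,5-diketones).

Step 3
Reactants: 5 (3S)-6,8-dimethoxy-1,3-dimethyl-3,4-dihydroisoquinoline
Product: 6 (1S,3S)-6,8-dimethoxy-1,3-dimethyl-1,2,3,4-tetrahydroisoquinoline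
Conditions: AlMe3, then LiAlH4, THF, −78 °C to 0 °C; H2O/aq. NaOH work-up
Reagents that add atoms: none
Why: In this Lewis-acid-assisted imine reduction the N–AlMe3 complex and the peri 8-methoxy group force the developing C1 methyl pseudo-axial, so hydride adds to the imine face that carries the C3 methyl and gives the 1,3-trans (1S,3S) amine (about 9:1 over cis, which is removed by chromatography; NaBH4 would give cis).

Step 4
Reactants: 7 3-methoxy-2-(trimethylsilyl)phenyl trifluoromethanesulfonate; 8 pentane-2,4-dione
Product: 11 8-methoxy-3-methylnaphthalen-1-ol, via 3-methoxybenzyne 9 (not isolated), via diketone 10 (not isolated)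
Conditions: CsF (2.5 equiv), MeCN, 80 °C; then KOH, MeOH, 50 °C; aq. HCl work-up
Reagents that add atoms: none
Why: In this aryne acyl-alkylation the enolate carbon of 8 adds meta to OMe, the aryl anion ortho to OMe attacks an acetyl carbonyl and the four-membered alkoxide fragments to δ-diketone 10, whose acetophenone enolate then closes onto the aliphatic ketone (intramolecular aldol condensation, dehydration, enolisation) to the naphthol; no stereocentre is formed.

Step 5
Reactants: 11 8-methoxy-3-methylnaphthalen-1-ol; 6 (1S,3S)-6,8-dimethoxy-1,3-dimethyl-1,2,3,4-tetrahydroisoquinoline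
Product: 12 4-[(1S,3S)-6,8-dimethoxy-1,3-dimethyl-1,2,3,4-tetrahydroisoquinolin-5-yl]-8-methoxy-3-methylnaphthalen-1-ol
Conditions: 6 (3 equiv), CF3CO2H (3.3 equiv), (CF3)2CHOH, −40 °C; PhI(OCOCF3)2 (1.0 equiv) added slowly, to 0 °C; aq. NaHCO3 work-up, excess 6 recovered
Reagents that add atoms: none
Why: Proposed new method: PhI(OCOCF3)2 exchanges a ligand for the naphthol O–H and, in the ionising fluoro alcohol, gives a naphthoxy-λ3-iodane (phenoxenium equivalent) whose electrophilic sites are C2 and C4 of the hydroxylated ring only; the most electron-rich free carbon of 6 (C5, para to 8-OMe and ortho to 6-OMe, the site at which this ring is halogenated) attacks the para carbon C4 in a Friedel–Crafts sense and tautomerisation restores the naphthol; N-protonation shields the amine and its benzylic C1–H from the oxidant and the excess of 6 competes with naphthol self-coupling; no stereocentre is touched and the stable axis forms as a roughly 1:1 separable pair; the closest known reactions are the hypervalent-iodine para-selective oxidative cross-coupling of phenols with methoxyarenes in fluoro alcohols, the C4 oxidation of 1-naphthols by the same reagent and enzymatic phenol-oxidative coupling.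

Step 6
Reactants: 12 4-[(1S,3S)-6,8-dimethoxy-1,3-dimethyl-1,2,3,4-tetrahydroisoquinolin-5-yl]-8-methoxy-3-methylnaphthalen-1-ol
Product: 13 (1S,3S)-5-(4,5-dimethoxy-2-methylnaphthalen-1-yl)-6,8-dimethoxy-1,3-dimethyl-1,2,3,4-tetrahydroisoquinoline
Conditions: CH2N2, Et2O–MeOH, 0 °C to rt; atropo-diastereomers separated on silica
Reagents that add atoms: diazomethane C=[N+]=[N-]
Why: In this phenol O-methylation the naphthol protonates diazomethane and the naphtholate is methylated by the methyldiazonium ion, whereas the secondary amine is not acidic enough to react, and neither stereocentre is touched.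

**Compound list**
1 | 1-(3,5-dimethoxyphenyl)propan-2-one | CC(=O)Cc1cc(OC)cc(OC)c1 | starting material
2 | 6,8-dimethoxy-1,3-dimethylisochromenylium (2-benzopyrylium) tetrafluoroborate | Cc1cc2cc(OC)cc(OC)c2c(C)[o+]1.F[B-](F)(F)F | intermediate
3 | 1-(2-acetyl-3,5-dimethoxyphenyl)propan-2-one | CC(=O)Cc1cc(OC)cc(OC)c1C(C)=O | intermediate
4 | 1-[2-[(2S)-2-aminopropyl]-4,6-dimethoxyphenyl]ethan-1-one | C[C@H](N)Cc1cc(OC)cc(OC)c1C(C)=O | intermediate
5 | (3S)-6,8-dimethoxy-1,3-dimethyl-3,4-dihydroisoquinoline | COc1cc(OC)c2c(c1)C[C@H](C)N=C2C | intermediate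
6 | (1S,3S)-6,8-dimethoxy-1,3-dimethyl-1,2,3,4-tetrahydroisoquinoline | COc1cc(OC)c2c(c1)C[C@H](C)N[C@H]2C | intermediate
7 | 3-methoxy-2-(trimethylsilyl)phenyl trifluoromethanesulfonate | COc1cccc(OS(=O)(=O)C(F)(F)F)c1[Si](C)(C)C | starting material
8 | pentane-2,4-dione | CC(=O)CC(C)=O | starting material
9 | 3-methoxybenzyne | COC1=CC=CC#C1 | intermediate
10 | 1-(2-acetyl-3-methoxyphenyl)propan-2-one | CC(=O)Cc1cccc(OC)c1C(C)=O | intermediate
11 | 8-methoxy-3-methylnaphthalen-1-ol | Cc1cc(O)c2c(OC)cccc2c1 | intermediate
12 | 4-[(1S,3S)-6,8-dimethoxy-1,3-dimethyl-1,2,3,4-tetrahydroisoquinolin-5-yl]-8-methoxy-3-methylnaphthalen-1-ol | COc1cc(OC)c2c(c1-c1c(C)cc(O)c3c(OC)cccc13)C[C@H](C)N[C@H]2C | intermediate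
13 | (1S,3S)-5-(4,5-dimethoxy-2-methylnaphthalen-1-yl)-6,8-dimethoxy-1,3-dimethyl-1,2,3,4-tetrahydroisoquinoline | COc1cc(OC)c2c(c1-c1c(C)cc(OC)c3c(OC)cccc13)C[C@H](C)N[C@H]2C | target

**Totals**
Total step count: 6. Longest linear sequence: 5 steps (steps 1, 2, 3, 5, 6); the naphthol branch is one step (step 4) before the union.

**Steps most likely to fail**

Step 5 (oxidative cross-coupling). The risks are naphthol self-coupling, over-oxidation of the product naphthol, attack at C7 instead of C5, and the four-fold ortho-substituted bond. The fallback sets out from 11 and 6 and comes back at 13, bypassing 12 and step 6. Naphthol 11 is brominated para to the hydroxyl (NBS, MeCN, 0 °C) to 4-bromo-8-methoxy-3-methylnaphthalen-1-ol F4. This is O-methylated (MeI, K2CO3, acetone) to 1-bromo-4,5-dimethoxy-2-methylnaphthalene F5. Bromine–lithium exchange and borylation (n-BuLi, THF, −78 °C; B(OMe)3; aq. HCl) give (4,5-dimethoxy-2-methylnaphthalen-1-yl)boronic acid F6. Amine 6 is iodinated as its ammonium salt (N-iodosuccinimide, CF3CO2H, 0 °C) to (1S,3S)-5-iodo-6,8-dimethoxy-1,3-dimethyl-1,2,3,4-tetrahydroisoquinoline F7. Suzuki coupling of F6 with F7 (Pd(OAc)2, 2-dicyclohexylphosphino-2',6'-dimethoxybiphenyl, K3PO4, toluene–H2O, 100 °C) gives 13 directly as the same separable pair of atropo-diastereomers.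

Step 2 (transaminase amination–cyclisation). The risks are poor acceptance of the doubly ortho-substituted arylacetone by the enzyme, and background reactions of the diketone (condensation with the amine donor to an N-alkylisoquinolinium salt, or aldol closure to a naphthol). The fallback sets out from 1 and comes back at 5, so it also bypasses step 1. Ketone 1 is condensed with (S)-1-phenylethylamine (Ti(OiPr)4) and the imine hydrogenated (H2, Raney Ni, EtOH) to (2S)-1-(3,5-dimethoxyphenyl)-N-[(1S)-1-phenylethyl]propan-2-amine F1, purified as its hydrochloride. Hydrogenolysis (H2, Pd/C, MeOH) gives (2S)-1-(3,5-dimethoxyphenyl)propan-2-amine F2. Acetylation (AcCl, Et3N, CH2Cl2) gives N-[(2S)-1-(3,5-dimethoxyphenyl)propan-2-yl]acetamide F3. Bischler–Napieralski cyclisation (POCl3, MeCN, reflux) then closes the ring para to a methoxy group and gives 5.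

Step 6 (chemoselective O-methylation). The risks are sluggish reaction of the peri-hydrogen-bonded naphthol and competing N-methylation. The fallback sets out from 12 and comes back at 13. The amine is protected (Boc2O, MeOH, 40 °C) as tert-butyl (1S,3S)-5-(4-hydroxy-5-methoxy-2-methylnaphthalen-1-yl)-6,8-dimethoxy-1,3-dimethyl-3,4-dihydro-1H-isoquinoline-2-carboxylate F8. The naphthol is methylated under forcing conditions (NaH, MeI, DMF, 0 °C) to tert-butyl (1S,3S)-5-(4,5-dimethoxy-2-methylnaphthalen-1-yl)-6,8-dimethoxy-1,3-dimethyl-3,4-dihydro-1H-isoquinoline-2-carboxylate F9. The carbamate is then cleaved (CF3CO2H, CH2Cl2) to 13.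

**Further compounds**
F1 | step 2 | (2S)-1-(3,5-dimethoxyphenyl)-N-[(1S)-1-phenylethyl]propan-2-amine | C[C@H](N[C@@H](C)c1ccccc1)Cc1cc(OC)cc(OC)c1
F2 | step 2 | (2S)-1-(3,5-dimethoxyphenyl)propan-2-amine | C[C@H](N)Cc1cc(OC)cc(OC)c1
F3 | step 2 | N-[(2S)-1-(3,5-dimethoxyphenyl)propan-2-yl]acetamide | C[C@H](NC(C)=O)Cc1cc(OC)cc(OC)c1
F4 | step 5 | 4-bromo-8-methoxy-3-methylnaphthalen-1-ol | Cc1cc(O)c2c(OC)cccc2c1Br
F5 | step 5 | 1-bromo-4,5-dimethoxy-2-methylnaphthalene | Cc1cc(OC)c2c(OC)cccc2c1Br
F6 | step 5 | (4,5-dimethoxy-2-methylnaphthalen-1-yl)boronic acid | Cc1cc(OC)c2c(OC)cccc2c1B(O)O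
F7 | step 5 | (1S,3S)-5-iodo-6,8-dimethoxy-1,3-dimethyl-1,2,3,4-tetrahydroisoquinoline | COc1cc(OC)c2c(c1I)C[C@H](C)N[C@H]2C
F8 | step 6 | tert-butyl (1S,3S)-5-(4-hydroxy-5-methoxy-2-methylnaphthalen-1-yl)-6,8-dimethoxy-1,3-dimethyl-3,4-dihydro-1H-isoquinoline-2-carboxylate | COc1cc(OC)c2c(c1-c1c(C)cc(O)c3c(OC)cccc13)C[C@H](C)N(C(=O)OC(C)(C)C)[C@H]2C
F9 | step 6 | tert-butyl (1S,3S)-5-(4,5-dimethoxy-2-methylnaphthalen-1-yl)-6,8-dimethoxy-1,3-dimethyl-3,4-dihydro-1H-isoquinoline-2-carboxylate | COc1cc(OC)c2c(c1-c1c(C)cc(OC)c3c(OC)cccc13)C[C@H](C)N(C(=O)OC(C)(C)C)[C@H]2C
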